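**Retrosynthetic overview**
1. Target 21 comes from its bis(benzyl ether) 20 by neutral hydrogenolysis.
2. C4–C(=O)Ar bond: Ir/Ni deoxygenative acyl cross-coupling (new) of diol 18 with N-aroylsuccinimide 15. C4 is set under control of C3.
3. ArCH2–C3 bond: Ni-catalysed cross-electrophile coupling of spiro-epoxide 11 with aryl bromide 4. The C3–O bond is never broken.
4. 11 comes from (S)-3-hydroxy-γ-butyrolactone 5 by methylenation, silylation and anti epoxidation. 4 and 15 both come from catechol 1.
5. Rings: both arenes (1) and the lactone (5) are bought in. Only a transient spiro-oxirane is formed (step 7) and opened (step 10).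

Assumption: a step is one operation that ends in an isolated product. Species made and consumed in the same flask are numbered but not counted as steps.

**Step 1**
Reactants: 1 catechol
Product: 2 guaiacol (2-methoxyphenol)
Conditions: MeI (1.0 equiv), K2CO3 (1.0 equiv), acetone, reflux; 1 in 1.5-fold excess
Reagents that add atoms: iodomethane, CI
Why: Williamson ether synthesis in which limiting MeI against excess catechol stops at the mono-ether, and veratrole and unreacted 1 are removed by extraction and distillation.

**Step 2**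
Reactants: 2 guaiacol
Product: 3 4-bromo-2-methoxyphenol
Conditions: NBS, MeCN, 0 °C to rt
Reagents that add atoms: N-bromosuccinimide, O=C1CCC(=O)N1Br
Why: Electrophilic aromatic bromination in which the free OH is the stronger donor, so bromine enters para to it.

**Step 3**
Reactants: 3 4-bromo-2-methoxyphenol
Product: 4 1-(benzyloxy)-4-bromo-2-methoxybenzene
Conditions: BnBr, K2CO3, DMF, rt
Reagents that add atoms: benzyl bromide, BrCc1ccccc1
Why: Williamson benzylation of the phenol gives a protecting group that survives organolithium, nickel and photoredox conditions and leaves under neutral hydrogenolysis.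

**Step 4**
Reactants: 5 (S)-3-hydroxy-γ-butyrolactone [(4S)-4-hydroxydihydrofuran-2(3H)-one]
Product: 7 (3S,4S)-3-[(dimethylamino)methyl]-4-hydroxydihydrofuran-2(3H)-one, via dilithium dianion 6 (not isolated)
Conditions: LiN(iPr)2 (2.2 equiv), THF, −78 to −40 °C; [CH2=NMe2]I, −78 to 0 °C; AcOH quench
Reagents that add atoms: N,N-dimethylmethyleneiminium iodide (Eschenmoser's salt), C=[N+](C)C.[I-]
Why: Mannich aminomethylation of the alkoxide–enolate dianion (Fráter–Seebach type), in which the alkoxide is too poor a leaving group for β-elimination and the iminium ion adds anti to the C4 oxygen, giving a trans C3 centre that step 5 erases.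

**Step 5**
Reactants: 7 (3S,4S)-3-[(dimethylamino)methyl]-4-hydroxydihydrofuran-2(3H)-one
Product: 9 (4S)-4-hydroxy-3-methylidenedihydrofuran-2(3H)-one [(S)-tulipalin B], via trimethylammonium iodide 8 (not isolated)
Conditions: MeI, MeOH, rt; then aq NaHCO3/CH2Cl2, rt
Reagents that add atoms: none
Why: N-quaternisation followed by a Hofmann-type E1cB elimination under bicarbonate installs the exocyclic methylene without touching the C4 stereocentre or isomerising to the tetronic acid.

**Step 6**
Reactants: 9 (S)-tulipalin B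
Product: 10 (4S)-4-[(tert-butyldimethylsilyl)oxy]-3-methylidenedihydrofuran-2(3H)-one
Conditions: TBSOTf, 2,6-lutidine, CH2Cl2, −78 to 0 °C
Reagents that add atoms: tert-butyldimethylsilyl triflate, CC(C)(C)[Si](C)(C)OS(=O)(=O)C(F)(F)F
Why: O-silylation with a non-nucleophilic base avoids Michael addition to the acrylate and places a bulky group that blocks one face of the alkene.

**Step 7**
Reactants: 10 (4S)-4-[(tert-butyldimethylsilyl)oxy]-3-methylidenedihydrofuran-2(3H)-one
Product: 11 (3S,7R)-7-[(tert-butyldimethylsilyl)oxy]-1,5-dioxaspiro[2.4]heptan-4-one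
Conditions: DMDO (acetone solution, 3 equiv), CH2Cl2, rt, 48 h
Reagents that add atoms: dimethyldioxirane, CC1(C)OO1
Why: Concerted dioxirane epoxidation of the acrylate-type alkene occurs on the face anti to the C4 silyloxy group, which sets the future tertiary carbinol carbon as S with oxygen trans to OTBS.

**Step 8**
Reactants: 4 1-(benzyloxy)-4-bromo-2-methoxybenzene
Product: 13 4-(benzyloxy)-3-methoxybenzoic acid, via aryllithium 12 (not isolated)
Conditions: nBuLi, THF, −78 °C; CO2 (g); then 1 M HCl
Reagents that add atoms: carbon dioxide, O=C=O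
Why: Bromine–lithium exchange followed by carboxylation is fast at −78 °C and leaves both ethers intact.

**Step 9**
Reactants: 13 4-(benzyloxy)-3-methoxybenzoic acid
Product: 15 1-[4-(benzyloxy)-3-methoxybenzoyl]pyrrolidine-2,5-dione, via acid chloride 14 (not isolated)
Conditions: (COCl)2, cat. DMF, CH2Cl2, 0 °C to rt, evaporate; succinimide, Et3N, CH2Cl2, 0 °C to rt
Reagents that add atoms: succinimide, O=C1CCC(=O)N1
Why: Acid chloride formation and N-acylation give a bench-stable imide whose weakened N–C(O) bond adds to low-valent nickel but does not acylate hindered alcohols.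

**Step 10**
Reactants: 11 (3S,7R)-7-[(tert-butyldimethylsilyl)oxy]-1,5-dioxaspiro[2.4]heptan-4-one; 4 1-(benzyloxy)-4-bromo-2-methoxybenzene
Product: 17 (3S,4R)-3-[4-(benzyloxy)-3-methoxybenzyl]-4-[(tert-butyldimethylsilyl)oxy]-3-hydroxydihydrofuran-2(3H)-one, via iodohydrin 16 (not isolated)
Conditions: NiCl2(dme) (10 mol %), 2,2'-bipyridine (10 mol %), NaI (25 mol %), Et3N·HCl (1.0 equiv), Mn powder (2 equiv), DMPU, rt
Reagents that add atoms: none
Why: Nickel-catalysed cross-electrophile coupling of an epoxide with an aryl bromide under iodide co-catalysis, in which iodide opens 11 at the unhindered CH2 to give 16 and its primary radical is captured by the aryl-nickel species from 4, so the CH2–aryl bond forms while the C3–O bond and its S configuration are untouched.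

**Step 11**
Reactants: 17 (3S,4R)-3-[4-(benzyloxy)-3-methoxybenzyl]-4-[(tert-butyldimethylsilyl)oxy]-3-hydroxydihydrofuran-2(3H)-one
Product: 18 (3S,4R)-3-[4-(benzyloxy)-3-methoxybenzyl]-3,4-dihydroxydihydrofuran-2(3H)-one
Conditions: HF·pyridine, THF, 0 °C to rt
Reagents that add atoms: none
Why: Fluoride-mediated desilylation under mildly acidic conditions frees the secondary alcohol without lactone opening or silyl migration.

**Step 12**
Reactants: 18 (3S,4R)-3-[4-(benzyloxy)-3-methoxybenzyl]-3,4-dihydroxydihydrofuran-2(3H)-one; 15 1-[4-(benzyloxy)-3-methoxybenzoyl]pyrrolidine-2,5-dione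
Product: 20 (3S,4S)-4-[4-(benzyloxy)-3-methoxybenzoyl]-3-[4-(benzyloxy)-3-methoxybenzyl]-3-hydroxydihydrofuran-2(3H)-one, via benzoxazoline adduct 19 (not isolated)
Conditions: 5,7-di-tert-butyl-3-phenylbenzoxazolium tetrafluoroborate (1.1 equiv), pyridine (1.1 equiv), MTBE, rt, 15 min, filter; then 15 (1.5 equiv), NiBr2(dtbbpy) (10 mol %), [Ir(ppy)2(dtbbpy)]PF6 (2 mol %), quinuclidine (1.2 equiv), MTBE/DMA, 450 nm LED, rt
Reagents that add atoms: none
Why: Proposed new method: a deoxygenative acyl cross-coupling in which the less hindered secondary OH of 18 condenses with the benzoxazolium salt to give 19, the excited iridium photocatalyst oxidises its nitrogen, quinuclidine removes the acetal C–H and β-scission expels the benzoxazolone to leave the C4 radical, while zerovalent nickel inserts into the N–C(O) bond of 15; the resulting aroyl complex of divalent nickel captures the radical on the face anti to the C3 benzyl group (syn to OH), and reductive elimination from trivalent nickel forms the C4–C(=O) bond as the 4S isomer (aroyl trans to benzyl, cis to OH), which should also be the thermodynamic epimer because of sterics and the OH···O=C hydrogen bond; the closest known reaction types are the metallaphotoredox deoxygenative arylation of NHC-activated alcohols with aryl halides and the photoredox/nickel acylation of alkyltrifluoroborates with N-acylsuccinimides.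

**Step 13**
Reactants: 20 (3S,4S)-4-[4-(benzyloxy)-3-methoxybenzoyl]-3-[4-(benzyloxy)-3-methoxybenzyl]-3-hydroxydihydrofuran-2(3H)-one
Product: 21 (3S,4S)-3-hydroxy-4-(4-hydroxy-3-methoxybenzoyl)-3-(4-hydroxy-3-methoxybenzyl)dihydrofuran-2(3H)-one (target)
Conditions: H2 (1 atm), Pd/C (10 wt %), EtOAc, rt, stopped after uptake of 2 equiv H2
Reagents that add atoms: none
Why: Catalytic hydrogenolysis cleaves aryl benzyl ethers much faster than it reduces the electron-rich aryl ketone, and the neutral medium avoids epimerisation, retro-aldol cleavage and dehydration of the β-hydroxy ketone.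

**Compound list**
1 | catechol | Oc1ccccc1O | starting material
2 | guaiacol (2-methoxyphenol) | COc1ccccc1O | intermediate
3 | 4-bromo-2-methoxyphenol | COc1cc(Br)ccc1O | intermediate
4 | 1-(benzyloxy)-4-bromo-2-methoxybenzene | COc1cc(Br)ccc1OCc1ccccc1 | intermediate
5 | (S)-3-hydroxy-γ-butyrolactone | O=C1C[C@H](O)CO1 | starting material
6 | dilithium alkoxide–enolate dianion of 5 | [Li+].[Li+].[O-]C1=C[C@H]([O-])CO1 | intermediate
7 | (3S,4S)-3-[(dimethylamino)methyl]-4-hydroxydihydrofuran-2(3H)-one | O=C1OC[C@@H](O)[C@@H]1CN(C)C | intermediate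
8 | [(3S,4S)-4-hydroxy-2-oxotetrahydrofuran-3-yl]methyl-trimethylammonium iodide | O=C1OC[C@@H](O)[C@@H]1C[N+](C)(C)C.[I-] | intermediate
9 | (4S)-4-hydroxy-3-methylidenedihydrofuran-2(3H)-one, (S)-tulipalin B | O=C1OC[C@@H](O)C1=C | intermediate
10 | (4S)-4-[(tert-butyldimethylsilyl)oxy]-3-methylidenedihydrofuran-2(3H)-one | O=C1OC[C@@H](O[Si](C)(C)C(C)(C)C)C1=C | intermediate
11 | (3S,7R)-7-[(tert-butyldimethylsilyl)oxy]-1,5-dioxaspiro[2.4]heptan-4-one | O=C1OC[C@@H](O[Si](C)(C)C(C)(C)C)[C@@]12CO2 | intermediate
12 | [4-(benzyloxy)-3-methoxyphenyl]lithium | [Li]c1ccc(OCc2ccccc2)c(OC)c1 | intermediate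
13 | 4-(benzyloxy)-3-methoxybenzoic acid | COc1cc(C(=O)O)ccc1OCc1ccccc1 | intermediate
14 | 4-(benzyloxy)-3-methoxybenzoyl chloride | COc1cc(C(=O)Cl)ccc1OCc1ccccc1 | intermediate
15 | 1-[4-(benzyloxy)-3-methoxybenzoyl]pyrrolidine-2,5-dione | COc1cc(C(=O)N2C(=O)CCC2=O)ccc1OCc1ccccc1 | intermediate
16 | (3S,4R)-4-[(tert-butyldimethylsilyl)oxy]-3-hydroxy-3-(iodomethyl)dihydrofuran-2(3H)-one | O=C1OC[C@@H](O[Si](C)(C)C(C)(C)C)[C@@]1(O)CI | intermediate
17 | (3S,4R)-3-[4-(benzyloxy)-3-methoxybenzyl]-4-[(tert-butyldimethylsilyl)oxy]-3-hydroxydihydrofuran-2(3H)-one | O=C1OC[C@@H](O[Si](C)(C)C(C)(C)C)[C@@]1(O)Cc1ccc(OCc2ccccc2)c(OC)c1 | intermediate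
18 | (3S,4R)-3-[4-(benzyloxy)-3-methoxybenzyl]-3,4-dihydroxydihydrofuran-2(3H)-one (hydroxyls trans) | O=C1OC[C@@H](O)[C@@]1(O)Cc1ccc(OCc2ccccc2)c(OC)c1 | intermediate
19 | C4-O-(5,7-di-tert-butyl-3-phenyl-2,3-dihydrobenzoxazol-2-yl) ether of 18 (acetal carbon unassigned) | O=C1OC[C@@H](OC2Oc3c(cc(cc3C(C)(C)C)C(C)(C)C)N2c2ccccc2)[C@@]1(O)Cc1ccc(OCc2ccccc2)c(OC)c1 | intermediate
20 | (3S,4S)-4-[4-(benzyloxy)-3-methoxybenzoyl]-3-[4-(benzyloxy)-3-methoxybenzyl]-3-hydroxydihydrofuran-2(3H)-one | O=C1OC[C@H](C(=O)c2ccc(OCc3ccccc3)c(OC)c2)[C@@]1(O)Cc1ccc(OCc2ccccc2)c(OC)c1 | intermediate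
21 | (3S,4S)-3-hydroxy-4-(4-hydroxy-3-methoxybenzoyl)-3-(4-hydroxy-3-methoxybenzyl)dihydrofuran-2(3H)-one | COc1cc(C[C@@]2(O)C(=O)OC[C@@H]2C(=O)c2ccc(O)c(OC)c2)ccc1O | target

**Total step count:** 13
**Longest linear sequence:** 8 steps (5 → 7 → 9 → 10 → 11 → 17 → 18 → 20 → 21). The two aryl branches from catechol each run 7 steps to the target.

**Steps most likely to fail**

Step 12, the new coupling, carries the most risk. The tertiary OH may compete for the benzoxazolium salt. The aroyl-nickel species may decarbonylate. Quinuclidine may also degrade the β-hydroxy ketone. The fallback uses known chemistry, sets out from 18 and comes back at 20. Tf2O/pyridine (CH2Cl2, −20 °C) converts the secondary hydroxyl into the C4-triflate of diol 18 F1. Bu4NI (rt) displaces it with inversion to give the C4-iodide (3R,4S)-3-[4-(benzyloxy)-3-methoxybenzyl]-3-hydroxy-4-iododihydrofuran-2(3H)-one F2. This isolated secondary iodide then enters an established nickel-catalysed reductive acylation with acid chloride 14 (NiCl2(dme), dtbbpy, Mn, DMA, 0 °C). No light, no base and no alcohol activation are involved, and the same radical capture anti to the benzyl group gives 20.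

Step 10 comes second. The glycidic-type epoxide is a poor Lewis base, low-valent metal may cleave its α-C–O bond reductively, and the electron-rich bromide adds slowly to nickel. The fallback replaces the radical coupling with a polar SN2 opening. It sets out from 4 and 11 and comes back at 17. Mg turnings in THF convert 4 into [4-(benzyloxy)-3-methoxyphenyl]magnesium bromide F3. With CuI (10 mol %) in THF at −40 °C, F3 attacks the epoxide CH2 of 11. The lactone carbonyl is shielded by the adjacent quaternary spiro carbon. NH4Cl work-up gives 17.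

Step 7 comes third. The alkene is electron-poor and hindered, so oxygen transfer is slow, and its facial selectivity alone defines C3. The fallback builds the oxirane stepwise, sets out from 10 and comes back at 11. OsO4 (cat.)/NMO in acetone/H2O dihydroxylates anti to the silyloxy group and gives (3S,4R)-4-[(tert-butyldimethylsilyl)oxy]-3-hydroxy-3-(hydroxymethyl)dihydrofuran-2(3H)-one F4. TsCl/pyridine sulfonylates only the primary hydroxyl to give the primary tosylate of F4 F5. K2CO3 in MeCN then closes the tertiary alkoxide onto CH2OTs, with the C3–O bond retained, to give 11.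

**Further compounds**
F1 | step 12 | C4-triflate of diol 18 | O=C1OC[C@@H](OS(=O)(=O)C(F)(F)F)[C@@]1(O)Cc1ccc(OCc2ccccc2)c(OC)c1
F2 | step 12 | (3R,4S)-3-[4-(benzyloxy)-3-methoxybenzyl]-3-hydroxy-4-iododihydrofuran-2(3H)-one | O=C1OC[C@H](I)[C@@]1(O)Cc1ccc(OCc2ccccc2)c(OC)c1
F3 | step 10 | [4-(benzyloxy)-3-methoxyphenyl]magnesium bromide | COc1cc([Mg]Br)ccc1OCc1ccccc1
F4 | step 7 | (3S,4R)-4-[(tert-butyldimethylsilyl)oxy]-3-hydroxy-3-(hydroxymethyl)dihydrofuran-2(3H)-one | O=C1OC[C@@H](O[Si](C)(C)C(C)(C)C)[C@@]1(O)CO
F5 | step 7 | primary tosylate of F4 | O=C1OC[C@@H](O[Si](C)(C)C(C)(C)C)[C@@]1(O)COS(=O)(=O)c1ccc(C)cc1
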